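The side chain is attached at C11–C12. Because O-6 and the C-11 branch are cis on the C6–C7 edge of the seven-membered ring, O-6 and the carbon that ends as the C-11 methyl (C-19) can be tied into a temporary cis-fused γ-lactone; C-11 is then the α-carbon of a rigid 5-7-5 tricycle. Alkylation of its lithium enolate with the enantiopure C12–C17 triflate forms the C11–C12 bond and sets C-11 from the convex face in one operation; afterwards the lactone carbonyl is reduced to CH3, which frees 6-OH. The tricyclic lactone is built from (S)-linalool by cuprate addition, Nozaki–Hiyama–Kishi butenolide formation and a 7-exo Heck closure.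

Key step: step 15

Remark: the hydroazulene is numbered C1–C10 (C1/C5 ring fusion, C2=C3, C4 and C6 carbinols, C7 side-chain carbon, C10 methylene carbon), the side chain C11(CH3)–C12–C13(OAc)–C14=C15, with C18 = exocyclic CH2, C19 = CH3 on C11, C20 = CH3 on C4; the target is then (1S,4S,5R,6S,7R,11R,13R). α is the face of H-1/H-5 (H-6, H-7, 4-O are α; C-20, O-6, C-11 are β). TBS = tert-butyldimethylsilyl, Tf = trifluoromethanesulfonyl. (S)-(+)-linalool of high enantiomeric purity is assumed.

Step 1
Reactants: 1 (S)-(+)-linalool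
Product: 3 tert-butyldimethylsilyl ether of (1S)-1-methylcyclopent-2-en-1-ol, via (1S)-1-methylcyclopent-2-en-1-ol 2 (not isolated)
Conditions: (H2IMes)(PCy3)Cl2Ru=CHPh (0.5 mol %), CH2Cl2, 40 °C; then 2,6-lutidine, TBSOTf, 0 °C
Reagents that add atoms: tert-butyldimethylsilyl trifluoromethanesulfonate, CC(C)(C)[Si](C)(C)OS(=O)(=O)C(F)(F)F
Why: Ring-closing metathesis of the 1,6-diene expels 2-methylpropene and leaves the carbinol stereocentre (C-4 of the target, from the chiral pool) untouched, and the volatile tertiary alcohol is silylated in the same flask.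

Step 2
Reactants: 3 tert-butyldimethylsilyl ether of (1S)-1-methylcyclopent-2-en-1-ol
Product: 4 (4S)-4-(tert-butyldimethylsilyloxy)-4-methylcyclopent-2-en-1-one
Conditions: Rh2(cap)4 (1 mol %), t-BuOOH (5 equiv), K2CO3, CH2Cl2, 23 °C
Reagents that add atoms: tert-butyl hydroperoxide, CC(C)(C)OO
Why: Rh(II)-catalysed allylic C–H oxidation converts the only allylic CH2 into the enone carbonyl, and no stereocentre is formed.

Step 3
Reactants: 4 (4S)-4-(tert-butyldimethylsilyloxy)-4-methylcyclopent-2-en-1-one
Product: 6 4-(tert-butyldimethylsilyloxy)-3-[(isopropoxydimethylsilyl)methyl]-4-methylcyclopent-1-en-1-yl triflate (CH2Si trans to OTBS), via chloromagnesium enolate 5 (not isolated)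
Conditions: (i-PrO)Me2SiCH2MgCl (1.5 equiv), CuBr·SMe2 (10 mol %), THF, −78 to −40 °C; then PhNTf2, DMPU, −78 to 0 °C
Reagents that add atoms: [(isopropoxydimethylsilyl)methyl]magnesium chloride, CC(C)O[Si](C)(C)C[Mg]Cl; N-phenyl-bis(trifluoromethanesulfonimide), O=S(=O)(N(c1ccccc1)S(=O)(=O)C(F)(F)F)C(F)(F)F
Why: Copper-catalysed 1,4-addition of the hydroxymethyl-anion equivalent should occur anti to the bulky OTBS group (setting C-5 with the new carbon cis to C-20), and O-sulfonylation of the regiodefined enolate fixes the position of the later C1=C2 alkene.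

Step 4
Reactants: 6 enol triflate
Product: 7 {[5-(tert-butyldimethylsilyloxy)-5-methylcyclopent-2-en-1-yl]methyl}(isopropoxy)dimethylsilane (CH2Si trans to OTBS)
Conditions: Pd(OAc)2 (5 mol %), PPh3 (10 mol %), HCO2H, n-Bu3N, DMF, 60 °C
Reagents that add atoms: none
Why: Palladium-catalysed formate hydrogenolysis of the enol triflate (oxidative addition, decarboxylation of formate, reductive elimination) replaces OTf by H and leaves the C1=C2 alkene and both stereocentres in place.

Step 5
Reactants: 7 alkoxysilane
Product: 8 [5-(tert-butyldimethylsilyloxy)-5-methylcyclopent-2-en-1-yl]methanol (CH2OH trans to OTBS)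
Conditions: KF, KHCO3, 30% H2O2, THF/MeOH, 23 °C
Reagents that add atoms: hydrogen peroxide, OO
Why: Tamao–Fleming oxidation replaces the C–Si bond by C–OH and tolerates the alkene and the silyl ether.

Step 6
Reactants: 8 primary alcohol
Product: 9 5-(tert-butyldimethylsilyloxy)-5-methylcyclopent-2-ene-1-carbaldehyde (CHO trans to OTBS)
Conditions: DMP (1,1,1-triacetoxy-1,2-benziodoxol-3-one), NaHCO3, CH2Cl2, 0 °C; used crude at once
Reagents that add atoms: none
Why: Buffered periodinane oxidation of the primary alcohol gives the β,γ-unsaturated aldehyde under neutral conditions that should not enolise C-5.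

Step 7
Reactants: 10 methyl acetoacetate; 11 2,3-dibromopropene
Product: 12 methyl 6-bromo-3-oxohept-6-enoate
Conditions: NaH, THF, 0 °C; n-BuLi, 0 °C; then 11, 0 to 23 °C
Reagents that add atoms: none
Why: γ-Alkylation of the acetoacetate dianion occurs at the more basic terminal carbanion by SN2 at the allylic bromide, leaving the vinylic bromide untouched.

Step 8
Reactants: 12 methyl 6-bromo-3-oxohept-6-enoate
Product: 13 methyl (2Z)-6-bromo-3-(trifluoromethylsulfonyloxy)hepta-2,6-dienoate
Conditions: Tf2O, aq. LiOH, toluene, 5 °C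
Reagents that add atoms: trifluoromethanesulfonic anhydride, O=S(=O)(OS(=O)(=O)C(F)(F)F)C(F)(F)F
Why: O-sulfonylation of the chelated lithium (Z)-enolate of the β-keto ester gives the (Z)-enol triflate, which places the ester cis to the carbon that will bond to C-6.

Step 9
Reactants: 9 aldehyde; 13 (Z)-enol triflate
Product: 15 4-(3-bromobut-3-en-1-yl)-5-[5-(tert-butyldimethylsilyloxy)-5-methylcyclopent-2-en-1-yl]furan-2(5H)-one (H-6 cis to H-5 in target numbering), via hydroxy ester 14 (not isolated)
Conditions: CrCl2 (4 equiv), NiCl2 (2 mol %), DMF, 23 °C; then PPTS (cat.), CH2Cl2, 23 °C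
Reagents that add atoms: none
Why: In this Nozaki–Hiyama–Kishi coupling nickel should insert into the activated vinyl triflate and not the 2-bromoalkene, the alkenylchromium adds to the aldehyde under Felkin–Anh control (fully substituted C-4 anti to the nucleophile), which should set C-6 with H-6 cis to H-5, and the (Z)-γ-hydroxy ester lactonises to the butenolide.

Step 10
Reactants: 15 butenolide
Product: 16 cis-4-(3-bromobut-3-en-1-yl)-5-[5-(tert-butyldimethylsilyloxy)-5-methylcyclopent-2-en-1-yl]dihydrofuran-2(3H)-one (H-6 and H-7 cis)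
Conditions: Cu(OAc)2·H2O (5 mol %), 1,2-bis(diphenylphosphino)benzene (5 mol %), PhMe2SiH, t-BuOH, toluene, 23 °C
Reagents that add atoms: none
Why: Copper hydride conjugate reduction delivers hydride to C-7 on the face opposite the cyclopentenyl group at C-6, which should give the cis-4,5-disubstituted lactone without touching the vinyl bromide or the isolated alkene.

Step 11
Reactants: 16 cis-lactone with vinyl bromide
Product: 17 tricyclic lactone (6β,19-olide of the hydroazulene, 4α-OTBS, C2=C3, C10=C18, H-1/H-5/H-6/H-7 all α)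
Conditions: Pd(OAc)2 (10 mol %), PPh3 (25 mol %), Ag2CO3, MeCN, 80 °C
Reagents that add atoms: none
Why: In this intramolecular Heck reaction oxidative addition at C-10 is followed by 7-exo syn-carbopalladation of C1=C2 from the face of the tether (H-1 cis to H-5) and syn β-hydride elimination towards C-3, the only side with a syn hydrogen, which creates the exocyclic methylene and the C2=C3 alkene together.

Step 12
Reactants: 18 (R)-2,3-O-isopropylideneglyceraldehyde
Product: 19 (4S)-2,2-dimethyl-4-(2-methylprop-1-en-1-yl)-1,3-dioxolane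
Conditions: i-PrPPh3I, n-BuLi, THF, 0 °C; then 18, −78 to 23 °C
Reagents that add atoms: isopropyltriphenylphosphonium iodide, CC(C)[P+](c1ccccc1)(c1ccccc1)c1ccccc1.[I-]
Why: Wittig olefination with the non-stabilised isopropylidene ylide builds the trisubstituted alkene, and the stereocentre (C-13 of the target) comes unchanged from the chiral pool.

Step 13
Reactants: 19 alkenyl dioxolane
Product: 20 (2S)-4-methylpent-3-ene-1,2-diol
Conditions: PPTS (cat.), MeOH, 23 °C
Reagents that add atoms: none
Why: Mild acid-catalysed transketalisation removes the acetonide without ionising the allylic C–O bond.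

Step 14
Reactants: 20 (2S)-4-methylpent-3-ene-1,2-diol
Product: 22 (2S)-2-(tert-butyldimethylsilyloxy)-4-methylpent-3-en-1-yl trifluoromethanesulfonate, via hydroxy triflate 21 (not isolated)
Conditions: Tf2O (1.05 equiv), 2,6-lutidine, CH2Cl2, −78 °C; then TBSOTf, −78 to −30 °C; used at once
Reagents that add atoms: trifluoromethanesulfonic anhydride, O=S(=O)(OS(=O)(=O)C(F)(F)F)C(F)(F)F; tert-butyldimethylsilyl trifluoromethanesulfonate, CC(C)(C)[Si](C)(C)OS(=O)(=O)C(F)(F)F
Why: Selective O-sulfonylation of the primary hydroxyl at −78 °C and silylation of the secondary hydroxyl in the same flask give a β-silyloxy primary triflate reactive enough for enolate alkylation.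

Step 15
Reactants: 17 tricyclic lactone; 22 (2S)-triflate
Product: 24 C11-alkylated tricyclic lactone (4α-OTBS, 13-OTBS, new C-11 substituent trans to C-8), via lithium enolate 23 (not isolated)
Conditions: LDA (1.1 equiv), THF, −78 °C; then 22 (1.4 equiv), −78 to −40 °C
Reagents that add atoms: none
Why: LDA deprotonates C-11 of the lactone to the lithium enolate 23, which displaces triflate from the primary carbon of 22 in an SN2 reaction and so forms the C11–C12 bond. The closest known reaction type is the trans-selective α-alkylation of β-substituted γ-butyrolactone enolates with primary alkyl triflates. No ring is closed. The new stereocentre C-11 is under substrate control: the electrophile approaches the enolate on the convex face of the cis-fused tricycle, anti to C-8 on the neighbouring C-7, which corresponds to 11R in the target once the carbonyl has become CH3, while C-13 is carried in unchanged from 22. The step needs C- over O-alkylation and substitution over E2 loss of triflic acid from 22; a lithium enolate in THF at −78 °C and the high SN2 reactivity of a primary triflate should secure both. The tertiary OTBS group keeps O-4 out of the reaction.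

Step 16
Reactants: 24 alkylated lactone
Product: 25 lactol (C-19 hemiacetal, anomer mixture)
Conditions: DIBAL-H (1.1 equiv), CH2Cl2, −78 °C
Reagents that add atoms: none
Why: Partial hydride reduction of the lactone stops at the tetrahedral aluminium hemiacetal at −78 °C, and the configuration at the new C-19 centre is of no consequence.

Step 17
Reactants: 25 lactol
Product: 27 4,13-bis(tert-butyldimethylsilyl) ether of the triol (6-OH free, C-19 = CH3), via tosylhydrazone 26 (not isolated)
Conditions: TsNHNH2, THF, 23 °C; then catecholborane, CHCl3, 0 °C; NaOAc·3H2O, reflux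
Reagents that add atoms: none
Why: The lactol condenses through its hydroxy-aldehyde form to the tosylhydrazone, and Caglioti reduction with catecholborane (hydride addition, loss of sulfinate and N2) turns C-19 into CH3 and frees 6-OH under weakly basic conditions that should not epimerise C-11.

Step 18
Reactants: 27 bis-silyl ether
Product: 28 triol (13-deacetyl target)
Conditions: TBAF, THF, 23 to 45 °C
Reagents that add atoms: none
Why: Fluoride-induced desilylation removes both TBS ethers, the tertiary allylic one at slightly raised temperature, without other change.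

Step 19
Reactants: 28 triol
Product: 29 target CNP0209568.2
Conditions: Ac2O (1.2 equiv), pyridine, CH2Cl2, 0 °C
Reagents that add atoms: acetic anhydride, CC(=O)OC(C)=O
Why: Nucleophilic acyl substitution with a slight excess of Ac2O should take the unhindered allylic 13-OH in preference to the 6-OH flanked by two methine carbons and the tertiary 4-OH.

Compound list
1 | (S)-(+)-linalool, (3S)-3,7-dimethylocta-1,6-dien-3-ol | C=C[C@@](C)(O)CCC=C(C)C | starting material
2 | (1S)-1-methylcyclopent-2-en-1-ol | C[C@@]1(O)C=CCC1 | intermediate (not isolated)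
3 | tert-butyldimethylsilyl ether of (1S)-1-methylcyclopent-2-en-1-ol | C[C@@]1(O[Si](C)(C)C(C)(C)C)C=CCC1 | intermediate
4 | (4S)-4-(tert-butyldimethylsilyloxy)-4-methylcyclopent-2-en-1-one | C[C@@]1(O[Si](C)(C)C(C)(C)C)C=CC(=O)C1 | intermediate
5 | chloromagnesium enolate of the 1,4-adduct (CH2Si trans to OTBS) | C[C@@]1(O[Si](C)(C)C(C)(C)C)[C@@H](C[Si](C)(C)OC(C)C)C=C(O[Mg]Cl)C1 | intermediate (not isolated)
6 | 4-(tert-butyldimethylsilyloxy)-3-[(isopropoxydimethylsilyl)methyl]-4-methylcyclopent-1-en-1-yl triflate (CH2Si trans to OTBS) | C[C@@]1(O[Si](C)(C)C(C)(C)C)[C@@H](C[Si](C)(C)OC(C)C)C=C(OS(=O)(=O)C(F)(F)F)C1 | intermediate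
7 | {[5-(tert-butyldimethylsilyloxy)-5-methylcyclopent-2-en-1-yl]methyl}(isopropoxy)dimethylsilane (trans) | C[C@@]1(O[Si](C)(C)C(C)(C)C)[C@@H](C[Si](C)(C)OC(C)C)C=CC1 | intermediate
8 | [5-(tert-butyldimethylsilyloxy)-5-methylcyclopent-2-en-1-yl]methanol (CH2OH trans to OTBS) | C[C@@]1(O[Si](C)(C)C(C)(C)C)[C@@H](CO)C=CC1 | intermediate
9 | 5-(tert-butyldimethylsilyloxy)-5-methylcyclopent-2-ene-1-carbaldehyde (CHO trans to OTBS) | C[C@@]1(O[Si](C)(C)C(C)(C)C)[C@@H](C=O)C=CC1 | intermediate
10 | methyl acetoacetate | COC(=O)CC(C)=O | starting material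
11 | 2,3-dibromopropene | C=C(Br)CBr | starting material
12 | methyl 6-bromo-3-oxohept-6-enoate | COC(=O)CC(=O)CCC(Br)=C | intermediate
13 | methyl (2Z)-6-bromo-3-(trifluoromethylsulfonyloxy)hepta-2,6-dienoate | COC(=O)/C=C(\OS(=O)(=O)C(F)(F)F)CCC(Br)=C | intermediate
14 | methyl (2Z)-6-bromo-3-{hydroxy[5-(tert-butyldimethylsilyloxy)-5-methylcyclopent-2-en-1-yl]methyl}hepta-2,6-dienoate | C=C(Br)CC/C(=C/C(=O)OC)[C@H](O)[C@H]1C=CC[C@]1(C)O[Si](C)(C)C(C)(C)C | intermediate (not isolated)
15 | 4-(3-bromobut-3-en-1-yl)-5-[5-(tert-butyldimethylsilyloxy)-5-methylcyclopent-2-en-1-yl]furan-2(5H)-one | C=C(Br)CCC1=CC(=O)O[C@@H]1[C@H]2C=CC[C@]2(C)O[Si](C)(C)C(C)(C)C | intermediate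
16 | cis-4-(3-bromobut-3-en-1-yl)-5-[5-(tert-butyldimethylsilyloxy)-5-methylcyclopent-2-en-1-yl]dihydrofuran-2(3H)-one | C=C(Br)CC[C@@H]1CC(=O)O[C@@H]1[C@H]2C=CC[C@]2(C)O[Si](C)(C)C(C)(C)C | intermediate
17 | tricyclic lactone: 6β,19-olide of the hydroazulene, 4α-OTBS, 4β-CH3, C2=C3, C10=C18, H-1/H-5/H-6/H-7 α | C=C1CC[C@@H]2CC(=O)O[C@@H]2[C@H]3[C@@H]1C=C[C@]3(C)O[Si](C)(C)C(C)(C)C | intermediate
18 | (R)-2,3-O-isopropylideneglyceraldehyde | O=C[C@H]1COC(C)(C)O1 | starting material
19 | (4S)-2,2-dimethyl-4-(2-methylprop-1-en-1-yl)-1,3-dioxolane | CC(C)=C[C@H]1COC(C)(C)O1 | intermediate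
20 | (2S)-4-methylpent-3-ene-1,2-diol | CC(C)=C[C@H](O)CO | intermediate
21 | (2S)-2-hydroxy-4-methylpent-3-en-1-yl trifluoromethanesulfonate | CC(C)=C[C@H](O)COS(=O)(=O)C(F)(F)F | intermediate (not isolated)
22 | (2S)-2-(tert-butyldimethylsilyloxy)-4-methylpent-3-en-1-yl trifluoromethanesulfonate | CC(C)=C[C@H](O[Si](C)(C)C(C)(C)C)COS(=O)(=O)C(F)(F)F | intermediate
23 | lithium enolate of lactone 17 | C=C1CC[C@@H]2C=C(O[Li])O[C@@H]2[C@H]3[C@@H]1C=C[C@]3(C)O[Si](C)(C)C(C)(C)C | intermediate (not isolated)
24 | C11-alkylated tricyclic lactone (C-12 trans to C-8, 13-OTBS, 4α-OTBS) | C=C1CC[C@@H]2[C@@H](C[C@H](C=C(C)C)O[Si](C)(C)C(C)(C)C)C(=O)O[C@@H]2[C@H]3[C@@H]1C=C[C@]3(C)O[Si](C)(C)C(C)(C)C | intermediate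
25 | lactol of 24 (C-19 hemiacetal, anomer mixture) | C=C1CC[C@@H]2[C@@H](C[C@H](C=C(C)C)O[Si](C)(C)C(C)(C)C)C(O)O[C@@H]2[C@H]3[C@@H]1C=C[C@]3(C)O[Si](C)(C)C(C)(C)C | intermediate
26 | C-19 tosylhydrazone of the ring-opened hydroxy aldehyde | C=C1CC[C@H]([C@@H](C[C@H](C=C(C)C)O[Si](C)(C)C(C)(C)C)C=NNS(=O)(=O)c3ccc(C)cc3)[C@H](O)[C@H]2[C@@H]1C=C[C@]2(C)O[Si](C)(C)C(C)(C)C | intermediate (not isolated)
27 | 4,13-bis(tert-butyldimethylsilyl) ether of triol 28 | C=C1CC[C@H]([C@H](C)C[C@H](C=C(C)C)O[Si](C)(C)C(C)(C)C)[C@H](O)[C@H]2[C@@H]1C=C[C@]2(C)O[Si](C)(C)C(C)(C)C | intermediate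
28 | (1S,4S,5R,6S,7R,11R,13R)-triol (13-deacetyl target) | C=C1CC[C@H]([C@H](C)C[C@H](C=C(C)C)O)[C@H](O)[C@H]2[C@@H]1C=C[C@]2(C)O | intermediate
29 | CNP0209568.2, the 13-acetate of 28 | C=C1CC[C@H]([C@H](C)C[C@H](C=C(C)C)OC(C)=O)[C@H](O)[C@H]2[C@@H]1C=C[C@]2(C)O | target

Total step count: 19. Longest linear sequence: 14 steps (steps 1–6, 9–11, 15–19).

Steps most likely to fail:

Step 11. The 7-exo insertion into the hindered 1,2-disubstituted cyclopentene may be slower than protodebromination of the alkenylpalladium or migration of the new double bonds.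

Step 9. The addition may show poor facial selectivity at the aldehyde (C-6 epimers), the β,γ-unsaturated aldehyde may enolise at C-5, or nickel may insert into the 2-bromoalkene. The fallback sets C-6 by reagent control and builds the butenolide by metathesis. It sets out from 9 and comes back at 15. 2,5-Dibromohexa-1,5-diene F1 (from hexa-1,5-diyne and HBr/Et4NBr) is monolithiated with t-BuLi at −100 °C and added to 9 to give the allylic alcohol F2, whatever its C-6 ratio. Periodinane oxidation gives the enone F3, which is reduced back to F2 as one C-6 epimer by Corey–Bakshi–Shibata reduction with the matched catalyst enantiomer. Acryloyl chloride/Et3N gives the acrylate F4, and ring-closing metathesis with the Ru catalyst of step 1 should close the butenolide 15.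

Step 15. E2 loss of triflic acid from 22 or proton transfer may compete with substitution, or facial control may be incomplete. The fallback uses strain-release opening of an epoxide instead of triflate displacement. It sets out from 17 and 20 and comes back at 24. Diol 20 is cyclodehydrated (PPh3, DIAD, Mitsunobu) to (S)-2-(2-methylprop-1-en-1-yl)oxirane F5. The lithium enolate of 17 is transmetallated with Et2AlCl and should open F5 at its CH2 terminus to give the hydroxy lactone F6. Silylation of F6 (TBSOTf, 2,6-lutidine) gives 24.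

Further compounds
F1 | step 9 | 2,5-dibromohexa-1,5-diene | C=C(Br)CCC(Br)=C
F2 | step 9 | 5-bromo-2-methylidene-1-[5-(tert-butyldimethylsilyloxy)-5-methylcyclopent-2-en-1-yl]hex-5-en-1-ol (C-6 configured as in 14) | C=C(Br)CCC(=C)[C@H](O)[C@H]1C=CC[C@]1(C)O[Si](C)(C)C(C)(C)C
F3 | step 9 | 5-bromo-2-methylidene-1-[5-(tert-butyldimethylsilyloxy)-5-methylcyclopent-2-en-1-yl]hex-5-en-1-one | C=C(Br)CCC(=C)C(=O)[C@H]1C=CC[C@]1(C)O[Si](C)(C)C(C)(C)C
F4 | step 9 | acrylate ester of F2 | C=CC(=O)O[C@@H](C(=C)CCC(Br)=C)[C@H]1C=CC[C@]1(C)O[Si](C)(C)C(C)(C)C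
F5 | step 15 | (S)-2-(2-methylprop-1-en-1-yl)oxirane | CC(C)=C[C@H]1CO1
F6 | step 15 | 13-hydroxy analogue of lactone 24 | C=C1CC[C@@H]2[C@@H](C[C@H](C=C(C)C)O)C(=O)O[C@@H]2[C@H]3[C@@H]1C=C[C@]3(C)O[Si](C)(C)C(C)(C)C
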